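## Retrosynthetic overview

1. The target is an (R)-4-methoxyisoindolin-1-one whose C3 carries a dearomatised, gem-diprenylated orcinol ring (a cyclic vinylogous acid); C3 is the only stereocentre.
2. Key disconnection C3–C3a (lactam ring, closed last). Both carbons are acceptor sites: C3a is β to the amide carbonyl and C3 is the β-carbon of an alkylidene-1,3-dione. C3a is therefore used with reversed polarity, as an aryl–palladium donor (aromatic homoenolate, d3 synthon) made reductively from the aryl bromide; a chiral bisphosphine sets (R)-C3 in this bond formation.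
3. The cyclisation substrate, an N-(2-bromoaroyl) enaminodione, comes from 2-bromo-3-methoxybenzamide, one carbon of DMF dimethyl acetal (C3) and the vinylogous acid.
4. The vinylogous acid (carbocycle, formed first) comes from 3,3-diprenylacetylacetone and ethyl acetate by aldol addition, Dieckmann-type ring closure and dehydration; the diketone comes from acetylacetone and prenyl bromide.
5. Ring order: carbocyclic dienone ring (step 2), then lactam ring (step 5); the benzene ring is bought.

Assumption: the vinylogous acid is drawn throughout as the 3-hydroxy-2,4-dienone tautomer of the target SMILES; the ligand enantiomer that gives the (R)-lactam in step 5 is chosen by trial.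

## Route

Step 1
Reactants: 1 acetylacetone (pentane-2,4-dione); 2 prenyl bromide (1-bromo-3-methylbut-2-ene)
Product: 4 3,3-bis(3-methylbut-2-en-1-yl)pentane-2,4-dione, via monoprenyl diketone 3 (not isolated)
Conditions: 2 (2.3 equiv), K2CO3 (3 equiv), Bu4NI (10 mol%), acetone, reflux
Reagents that add atoms: none
Why: Twofold SN2 C-alkylation of the acetylacetone enolate with a reactive allylic bromide (iodide catalysis) builds the quaternary carbon; O-alkylated by-products are removed by chromatography and no stereocentre is formed.

Step 2
Reactants: 4 3,3-bis(3-methylbut-2-en-1-yl)pentane-2,4-dione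
Product: 7 3-hydroxy-5-methyl-6,6-bis(3-methylbut-2-en-1-yl)cyclohexa-2,4-dien-1-one, via hydroxy ester 5 (not isolated), via hydroxy dione 6 (not isolated)
Conditions: LiN(iPr)2 (1.1 equiv), EtOAc (1.05 equiv), THF, −78 °C; 4 (1.0 equiv), −78 °C; LiN(iPr)2 (1.2 equiv), −78 to 0 °C; then 1 M HCl, THF, rt
Reagents that add atoms: ethyl acetate, CCOC(C)=O
Why: Lithiated ethyl acetate adds once to one of the two equivalent ketones of 4 (aldol addition, kept cold to suppress retro-aldol cleavage), the methyl ketone enolate made by the second portion of base closes the six-membered ring on the ester (Dieckmann-type Claisen condensation, as in the dimedone synthesis), and the racemic tertiary β-hydroxy ketone 6 dehydrates on acidic work-up to the conjugated vinylogous acid, which removes its stereocentre.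

Step 3
Reactants: 8 2-bromo-3-methoxybenzoic acid
Product: 10 2-bromo-3-methoxybenzamide, via acyl imidazolide 9 (not isolated)
Conditions: 1,1'-carbonyldiimidazole (1.2 equiv), THF, rt; then 28% aq. NH3, 0 °C to rt
Reagents that add atoms: ammonia, N
Why: Standard amide formation by carbonyldiimidazole activation of the acid and aminolysis of the acyl imidazolide; no stereocentre is formed.

Step 4
Reactants: 10 2-bromo-3-methoxybenzamide; 7 3-hydroxy-5-methyl-6,6-bis(3-methylbut-2-en-1-yl)cyclohexa-2,4-dien-1-one
Product: 12 2-bromo-3-methoxy-N-{[4-methyl-5,5-bis(3-methylbut-2-en-1-yl)-2,6-dioxocyclohex-3-en-1-ylidene]methyl}benzamide, via N-acylformamidine 11 (not isolated)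
Conditions: 10, Me2NCH(OMe)2 (1.5 equiv), toluene, 90 °C, evaporate; then 7 (1.0 equiv), AcOH (2 equiv), toluene, 60 °C
Reagents that add atoms: N,N-dimethylformamide dimethyl acetal, COC(OC)N(C)C
Why: Primary amides condense cleanly with DMF dimethyl acetal to N-acylformamidines, and the acidic dione 7 then attacks the amidine carbon through C2, its only nucleophilic carbon (Knoevenagel/Mannich-type condensation of an active methylene compound with a formamidine), the protonated dimethylamino group being expelled in acetic acid to give the hydrogen-bonded N-acyl enaminodione; the E/Z isomers about the push–pull C=C interconvert, so its geometry is of no consequence.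

Step 5
Reactants: 12 2-bromo-3-methoxy-N-{[4-methyl-5,5-bis(3-methylbut-2-en-1-yl)-2,6-dioxocyclohex-3-en-1-ylidene]methyl}benzamide
Product: 13 (3R)-3-[2-hydroxy-4-methyl-5,5-bis(3-methylbut-2-en-1-yl)-6-oxocyclohexa-1,3-dien-1-yl]-4-methoxy-2,3-dihydro-1H-isoindol-1-one
Conditions: Pd(OAc)2 (5 mol%), the appropriate DTBM-SEGPHOS enantiomer (6 mol%), HCO2Na (2 equiv), HCO2H (1 equiv), degassed DMF, 80 °C
Reagents that add atoms: none
Why: Proposed new method: oxidative addition of zerovalent palladium into the C–Br bond turns C3a (normally an acceptor, β to the amide carbonyl) into an arylpalladium donor (aromatic homoenolate, d3 equivalent), which adds 5-exo to the electrophilic CH carbon of the alkylidene-1,3-dione to give a palladium 1,3-diketonate that cannot undergo β-hydride elimination and is released by protonolysis, formate returning divalent palladium to the zerovalent state, and the face of the C=C bond is chosen in the migratory insertion inside the chiral bisphosphine pocket, which sets (R)-C3; the closest known chemistry is the Cacchi hydroarylation of enones, asymmetric intramolecular reductive Heck cyclisations (3-arylindanones, oxindoles, dihydrobenzofurans) and Heck cyclisations of N-(2-halobenzoyl)enaminones to isoindolinones.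

## Compound list

1 | acetylacetone (pentane-2,4-dione) | CC(=O)CC(C)=O | starting material
2 | prenyl bromide (1-bromo-3-methylbut-2-ene) | CC(C)=CCBr | starting material
3 | 3-(3-methylbut-2-en-1-yl)pentane-2,4-dione | CC(=O)C(CC=C(C)C)C(C)=O | intermediate
4 | 3,3-bis(3-methylbut-2-en-1-yl)pentane-2,4-dione | CC(=O)C(CC=C(C)C)(CC=C(C)C)C(C)=O | intermediate
5 | ethyl 3-hydroxy-3-methyl-4,4-bis(3-methylbut-2-en-1-yl)-5-oxohexanoate (racemic) | CCOC(=O)CC(C)(O)C(CC=C(C)C)(CC=C(C)C)C(C)=O | intermediate
6 | 5-hydroxy-5-methyl-4,4-bis(3-methylbut-2-en-1-yl)cyclohexane-1,3-dione (racemic) | CC1(O)CC(=O)CC(=O)C1(CC=C(C)C)CC=C(C)C | intermediate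
7 | 3-hydroxy-5-methyl-6,6-bis(3-methylbut-2-en-1-yl)cyclohexa-2,4-dien-1-one (enol form of 5-methyl-6,6-diprenylcyclohex-4-ene-1,3-dione) | CC1=CC(O)=CC(=O)C1(CC=C(C)C)CC=C(C)C | intermediate
8 | 2-bromo-3-methoxybenzoic acid | COc1cccc(C(=O)O)c1Br | starting material
9 | (2-bromo-3-methoxyphenyl)(1H-imidazol-1-yl)methanone | COc1cccc(C(=O)n2ccnc2)c1Br | intermediate
10 | 2-bromo-3-methoxybenzamide | COc1cccc(C(N)=O)c1Br | intermediate
11 | (E)-2-bromo-N-[(dimethylamino)methylidene]-3-methoxybenzamide | COc1cccc(C(=O)/N=C/N(C)C)c1Br | intermediate
12 | 2-bromo-3-methoxy-N-{[4-methyl-5,5-bis(3-methylbut-2-en-1-yl)-2,6-dioxocyclohex-3-en-1-ylidene]methyl}benzamide (E/Z mixture about the exocyclic C=C, interconverting) | COc1cccc(C(=O)NC=C2C(=O)C=C(C)C(CC=C(C)C)(CC=C(C)C)C2=O)c1Br | intermediate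
13 | (3R)-3-[2-hydroxy-4-methyl-5,5-bis(3-methylbut-2-en-1-yl)-6-oxocyclohexa-1,3-dien-1-yl]-4-methoxy-2,3-dihydro-1H-isoindol-1-one | COc1cccc2c1[C@H](C1=C(O)C=C(C)C(CC=C(C)C)(CC=C(C)C)C1=O)NC2=O | target

## Step count and risks

Total step count: 5. Longest linear sequence: 4 (steps 1, 2, 4, 5; step 3 is a one-step side branch).

The three steps most likely to fail:

**Step 5 (reductive cyclisation).** Hydrodebromination, β-hydride elimination to the 3-ylidene lactam, slow reaction through the minor amide rotamer, or low enantioselectivity may intervene. The fallback sets out from 7 and comes back to the route at 13. Commercial 3-methoxybenzonitrile is lithiated between its two substituents with lithium 2,2,6,6-tetramethylpiperidide (THF, −78 °C) and formylated with DMF to give 2-formyl-3-methoxybenzonitrile F1. Aqueous K2CO3 converts this, by hydrate addition to the nitrile and rearrangement, into racemic 3-hydroxy-4-methoxy-2,3-dihydro-1H-isoindol-1-one F2. F2 and 7 are then joined with a chiral phosphoric acid, (R)- or (S)-3,3'-bis(2,4,6-triisopropylphenyl)-1,1'-binaphthyl-2,2'-diyl hydrogen phosphate (10 mol%, toluene, 4 Å sieves). The acid ionises F2 to an N-acyliminium phosphate ion pair and directs C2 of 7 to one face (asymmetric Mannich-type amidoalkylation), which gives 13 directly.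

**Step 2 (one-pot aldol / ring closure / dehydration).** The hindered lithium aldolate may fragment by retro-aldol cleavage, or the symmetric diketone may react twice. The fallback sets out from 4 and comes back to the route at 6. The kinetic methyl enolate of 4 (LiN(iPr)2, 2.1 equiv, THF, −78 °C) is C-acetylated with 1-acetylbenzotriazole to give 3,3-bis(3-methylbut-2-en-1-yl)heptane-2,4,6-trione F3. In pH 9 buffer F3 undergoes a biomimetic intramolecular aldol reaction, its terminal methyl group attacking the hindered ketone, which gives hydroxy dione 6; this is dehydrated with dilute acid to 7 as before.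

**Step 4 (formamidine condensation).** The aminal intermediate may instead expel the amide and give the dimethylaminomethylidene dione. The fallback sets out from 7 and comes back to the route at 12. Heating 7 with triethyl orthoformate and NH4OAc gives 2-(aminomethylidene)-5-methyl-6,6-bis(3-methylbut-2-en-1-yl)cyclohex-4-ene-1,3-dione F4. Its sodium salt (NaH, THF) is N-acylated with acyl imidazolide 9, prepared as in step 3, to give 12.

Further compounds
F1 | step 5 | 2-formyl-3-methoxybenzonitrile | COc1cccc(C#N)c1C=O
F2 | step 5 | 3-hydroxy-4-methoxy-2,3-dihydro-1H-isoindol-1-one (racemic) | COc1cccc2c1C(O)NC2=O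
F3 | step 2 | 3,3-bis(3-methylbut-2-en-1-yl)heptane-2,4,6-trione | CC(=O)CC(=O)C(CC=C(C)C)(CC=C(C)C)C(C)=O
F4 | step 4 | 2-(aminomethylidene)-5-methyl-6,6-bis(3-methylbut-2-en-1-yl)cyclohex-4-ene-1,3-dione | NC=C1C(=O)C=C(C)C(CC=C(C)C)(CC=C(C)C)C1=O
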